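**Retrosynthetic overview**

1. The C1' 3-methylbut-2-enoate and the free C5 hydroxyl are installed or unmasked last. The quinone ring B comes from para-oxidation of a 1-naphthol, which is the isomer of a 1,4-oxygen-bridged dihydronaphthalene.
2. The plan rests on one feature: ring B is a bare four-carbon unit (C1 carbonyl, C2=C3, C4 carbonyl, no substituents) fused at C4a–C8a to a ring A whose other four positions are all different (C5–OH, C6–H, C7 bearing C1', C8–OMe). C8a–C1 and C4–C4a are therefore cut together, giving furan and a ring A aryne.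
3. The aryne is released from a ring A bromide (Br on the future C4a, H on the future C8a) that already carries the methyl ether, a methoxymethyl ether and the silyl-protected (R) side chain.
4. The bromide comes from 5-hydroxy-2-methoxybenzaldehyde: acetal protection, asymmetric allylboration (sets C1'), silylation, bromination para to the side chain, cross-metathesis to the prenyl terminus.
5. Ring order: ring A is purchased; ring B is the only ring made, in step 6.

Key step: step 6

Remark on the chemistry: ring positions are named with the target numbering (C5 oxygen, C7 side chain, C8 methoxy); opening of the oxygen bridge in step 7 is not expected to be regioselective, so both 1-naphthols are oxidised in the same flask, where each gives the same quinone.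

**Route**

Step 1
Reactants: 1 5-hydroxy-2-methoxybenzaldehyde
Product: 2 2-methoxy-5-(methoxymethoxy)benzaldehyde
Conditions: MOMCl, iPr2NEt, CH2Cl2, 0 °C to rt
Reagents that add atoms: chloromethyl methyl ether, COCCl
Why: O-alkylation of the phenol to its methoxymethyl ether under amine base leaves the aldehyde untouched and gives a group that survives the boron, lithium amide and fluoride steps ahead.

Step 2
Reactants: 2 2-methoxy-5-(methoxymethoxy)benzaldehyde
Product: 4 (R)-1-[2-methoxy-5-(methoxymethoxy)phenyl]but-3-en-1-ol, via borinate ester 3 (not isolated)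
Conditions: (+)-Ipc2B(allyl) (from (−)-α-pinene, 1 M in pentane), Et2O, −78 °C; then 3 M NaOH, 30% H2O2, 0 °C to rt
Reagents that add atoms: (+)-B-allyldiisopinocampheylborane, C=CCB([C@H]1C[C@H]2C[C@@H]([C@@H]1C)C2(C)C)[C@H]1C[C@H]2C[C@@H]([C@@H]1C)C2(C)C
Why: Brown allylboration through a chair Zimmerman–Traxler transition state; the reagent derived from (−)-α-pinene delivers allyl to the Re face of an aryl aldehyde, which should set C1' as (R), and oxidative work-up frees the alcohol.

Step 3
Reactants: 4 (R)-1-[2-methoxy-5-(methoxymethoxy)phenyl]but-3-en-1-ol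
Product: 5 (R)-tert-butyl{1-[2-methoxy-5-(methoxymethoxy)phenyl]but-3-enyloxy}dimethylsilane
Conditions: TBSCl, imidazole, DMAP (cat.), DMF, rt
Reagents that add atoms: tert-butyldimethylsilyl chloride, CC(C)(C)[Si](C)(C)Cl
Why: Silyl ether formation on the secondary benzylic alcohol gives a base-stable mask that tolerates the lithium amide of step 6 and does not touch the C1'–O bond.

Step 4
Reactants: 5 (R)-tert-butyl{1-[2-methoxy-5-(methoxymethoxy)phenyl]but-3-enyloxy}dimethylsilane
Product: 6 (R)-{1-[4-bromo-2-methoxy-5-(methoxymethoxy)phenyl]but-3-enyloxy}(tert-butyl)dimethylsilane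
Conditions: NBS, MeCN, 0 °C to rt, dark
Reagents that add atoms: N-bromosuccinimide, O=C1CCC(=O)N1Br
Why: Electrophilic aromatic bromination should go to the position para to the alkyl side chain and ortho to the acetal oxygen, as in 2,5-dialkoxytoluenes, because the other acetal-ortho site is blocked by the branched side chain; a monosubstituted alkene reacts with NBS in dry acetonitrile far more slowly than this dialkoxyarene, which is why bromination precedes step 5.

Step 5
Reactants: 6 (R)-{1-[4-bromo-2-methoxy-5-(methoxymethoxy)phenyl]but-3-enyloxy}(tert-butyl)dimethylsilane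
Product: 7 (R)-{1-[4-bromo-2-methoxy-5-(methoxymethoxy)phenyl]-4-methylpent-3-enyloxy}(tert-butyl)dimethylsilane
Conditions: second-generation Grubbs catalyst RuCl2(=CHPh)(H2IMes)(PCy3) (5 mol %), 2-methylbut-2-ene (excess), CH2Cl2, 40 °C
Reagents that add atoms: 2-methylbut-2-ene, CC=C(C)C
Why: Olefin cross-metathesis of a terminal alkene with excess 2-methylbut-2-ene exchanges the methylidene for an isopropylidene terminus, and the aryl bromide, acetal and silyl ether are inert to the ruthenium carbene.

Step 6
Reactants: 7 (R)-{1-[4-bromo-2-methoxy-5-(methoxymethoxy)phenyl]-4-methylpent-3-enyloxy}(tert-butyl)dimethylsilane; 8 furan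
Product: 11 8-methoxy-5-(methoxymethoxy)-7-[(R)-1-(tert-butyldimethylsilyloxy)-4-methylpent-3-enyl]-1,4-dihydro-1,4-epoxynaphthalene (both bridgehead epimers), via aryllithium 9 (not isolated), via aryne 10 (not isolated)
Conditions: LiN(iPr)2 (1.5 equiv), furan (15 equiv), THF, −78 °C to rt
Reagents that add atoms: none
Why: LiN(iPr)2 removes the ring proton flanked by the C8 methoxy group and the bromine (C8a–H) to give aryllithium 9, which on warming loses LiBr to aryne 10 with its strained bond at C4a–C8a. Furan, present in large excess, then adds across that bond in a concerted [4+2] cycloaddition that forms C8a–C1 and C4–C4a together, so the six-membered carbocycle of ring B closes by intermolecular annulation onto ring A as its 1,4-oxygen-bridged dihydro form. The closest known reaction type is the benzyne–furan Diels–Alder reaction of 3,6-dialkoxybenzynes released from 2-bromo-1,4-dialkoxybenzenes with lithium amides. No lasting stereocentre is created: the two bridgehead carbons form without control relative to C1' and both end as carbonyl carbons, while C1' is untouched. The step needs site-selective deprotonation and fast trapping: the C8a proton is acidified inductively by both flanking substituents, whereas an anion at C6 has no leaving group beside it and simply reprotonates, and the excess of furan should outcompete addition of diisopropylamine or of 9 to the aryne. Because furan is symmetrical and C1 and C4 become equivalent carbonyls, the orientation of addition is immaterial.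

Step 7
Reactants: 11 8-methoxy-5-(methoxymethoxy)-7-[(R)-1-(tert-butyldimethylsilyloxy)-4-methylpent-3-enyl]-1,4-dihydro-1,4-epoxynaphthalene
Product: 14 8-methoxy-5-(methoxymethoxy)-7-[(R)-1-(tert-butyldimethylsilyloxy)-4-methylpent-3-enyl]naphthalene-1,4-dione, via 1-naphthol 12 (not isolated), via regioisomeric 1-naphthol 13 (not isolated)
Conditions: CSA (10 mol %), CH2Cl2, 0 °C; then Et3N (20 mol %), solvent switch to MeCN; Co(salen) (10 mol %), O2 (1 atm), rt
Reagents that add atoms: dioxygen, O=O
Why: Acid-catalysed isomerisation of an oxabenzonorbornadiene to a 1-naphthol (bridge C–O ionisation to an allylic, benzylic cation stabilised by the ortho alkoxy group, then proton loss and tautomerisation) should need only catalytic acid in an aprotic solvent on this electron-rich ring and gives 12 or 13 according to which bridge C–O bond ionises, and the salcomine-type oxygenation of a phenol with a free para position, catalysed by the divalent cobalt complex Co(salen), then converges both air-sensitive naphthols on the same 1,4-dione in the same flask, while ring A, which has no free hydroxyl, the acetal, the silyl ether and the trisubstituted alkene should be left alone.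

Step 8
Reactants: 14 8-methoxy-5-(methoxymethoxy)-7-[(R)-1-(tert-butyldimethylsilyloxy)-4-methylpent-3-enyl]naphthalene-1,4-dione
Product: 15 7-[(R)-1-hydroxy-4-methylpent-3-enyl]-8-methoxy-5-(methoxymethoxy)naphthalene-1,4-dione
Conditions: HF·pyridine, pyridine, THF, 0 °C to rt
Reagents that add atoms: none
Why: Fluoride desilylation driven by the Si–F bond, run with buffered HF·pyridine, avoids the basic conditions that degrade quinones and leaves the methoxymethyl ether, the alkene and the C1'–O bond intact.

Step 9
Reactants: 15 7-[(R)-1-hydroxy-4-methylpent-3-enyl]-8-methoxy-5-(methoxymethoxy)naphthalene-1,4-dione; 16 3-methylbut-2-enoic acid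
Product: 17 (R)-1-[8-methoxy-5-(methoxymethoxy)-1,4-dioxo-1,4-dihydronaphthalen-7-yl]-4-methylpent-3-enyl 3-methylbut-2-enoate
Conditions: DCC, DMAP (cat.), CH2Cl2, 0 °C to rt
Reagents that add atoms: none
Why: Steglich esterification acylates the secondary alcohol on oxygen, so C1' keeps its configuration, and the carbodiimide method avoids the ketene pathway that deconjugates this acyl group when its acid chloride meets an amine base.

Step 10
Reactants: 17 (R)-1-[8-methoxy-5-(methoxymethoxy)-1,4-dioxo-1,4-dihydronaphthalen-7-yl]-4-methylpent-3-enyl 3-methylbut-2-enoate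
Product: 18 (R)-1-(5-hydroxy-8-methoxy-1,4-dioxo-1,4-dihydronaphthalen-7-yl)-4-methylpent-3-enyl 3-methylbut-2-enoate
Conditions: TFA–CH2Cl2 (1:9), 0 °C; aq NaHCO3
Reagents that add atoms: none
Why: Acid-catalysed acetal cleavage should be fast for a methoxymethyl ether on the electron-poor peri oxygen, whose phenol is a good leaving group and ends hydrogen-bonded to the C4 carbonyl, while the C8 methyl ether, the ester and the quinone should survive brief cold exposure.

**Compound list**

1 | 5-hydroxy-2-methoxybenzaldehyde | COc1ccc(O)cc1C=O | starting material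
2 | 2-methoxy-5-(methoxymethoxy)benzaldehyde | COc1ccc(OCOC)cc1C=O | intermediate
3 | (R)-1-[2-methoxy-5-(methoxymethoxy)phenyl]but-3-enyl bis(isopinocampheyl)borinate (isopinocampheyl groups from (−)-α-pinene) | COc1ccc(OCOC)cc1[C@@H](CC=C)OB([C@H]1C[C@H]2C[C@@H]([C@@H]1C)C2(C)C)[C@H]1C[C@H]2C[C@@H]([C@@H]1C)C2(C)C | intermediate
4 | (R)-1-[2-methoxy-5-(methoxymethoxy)phenyl]but-3-en-1-ol | COc1ccc(OCOC)cc1[C@@H](CC=C)O | intermediate
5 | (R)-tert-butyl{1-[2-methoxy-5-(methoxymethoxy)phenyl]but-3-enyloxy}dimethylsilane | COc1ccc(OCOC)cc1[C@@H](CC=C)O[Si](C)(C)C(C)(C)C | intermediate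
6 | (R)-{1-[4-bromo-2-methoxy-5-(methoxymethoxy)phenyl]but-3-enyloxy}(tert-butyl)dimethylsilane | COc1cc(Br)c(OCOC)cc1[C@@H](CC=C)O[Si](C)(C)C(C)(C)C | intermediate
7 | (R)-{1-[4-bromo-2-methoxy-5-(methoxymethoxy)phenyl]-4-methylpent-3-enyloxy}(tert-butyl)dimethylsilane | COc1cc(Br)c(OCOC)cc1[C@@H](CC=C(C)C)O[Si](C)(C)C(C)(C)C | intermediate
8 | furan | c1ccoc1 | starting material
9 | aryllithium: 7 lithiated at the ring carbon between the methoxy group and the bromine | COc1c([Li])c(Br)c(OCOC)cc1[C@@H](CC=C(C)C)O[Si](C)(C)C(C)(C)C | intermediate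
10 | aryne: 3-methoxy-6-(methoxymethoxy)-4-[(R)-1-(tert-butyldimethylsilyloxy)-4-methylpent-3-enyl]benzyne | COC1=C([C@@H](CC=C(C)C)O[Si](C)(C)C(C)(C)C)C=C(OCOC)C#C1 | intermediate
11 | 8-methoxy-5-(methoxymethoxy)-7-[(R)-1-(tert-butyldimethylsilyloxy)-4-methylpent-3-enyl]-1,4-dihydro-1,4-epoxynaphthalene (both bridgehead epimers) | COc1c([C@@H](CC=C(C)C)O[Si](C)(C)C(C)(C)C)cc(OCOC)c2c1C1C=CC2O1 | intermediate
12 | 8-methoxy-5-(methoxymethoxy)-7-[(R)-1-(tert-butyldimethylsilyloxy)-4-methylpent-3-enyl]naphthalen-1-ol | COc1c([C@@H](CC=C(C)C)O[Si](C)(C)C(C)(C)C)cc(OCOC)c2cccc(O)c12 | intermediate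
13 | 5-methoxy-8-(methoxymethoxy)-6-[(R)-1-(tert-butyldimethylsilyloxy)-4-methylpent-3-enyl]naphthalen-1-ol (regioisomer of 12) | COc1c([C@@H](CC=C(C)C)O[Si](C)(C)C(C)(C)C)cc(OCOC)c2c(O)cccc12 | intermediate
14 | 8-methoxy-5-(methoxymethoxy)-7-[(R)-1-(tert-butyldimethylsilyloxy)-4-methylpent-3-enyl]naphthalene-1,4-dione | COc1c([C@@H](CC=C(C)C)O[Si](C)(C)C(C)(C)C)cc(OCOC)c2c1C(=O)C=CC2=O | intermediate
15 | 7-[(R)-1-hydroxy-4-methylpent-3-enyl]-8-methoxy-5-(methoxymethoxy)naphthalene-1,4-dione | COc1c([C@@H](CC=C(C)C)O)cc(OCOC)c2c1C(=O)C=CC2=O | intermediate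
16 | 3-methylbut-2-enoic acid | CC(C)=CC(=O)O | starting material
17 | (R)-1-[8-methoxy-5-(methoxymethoxy)-1,4-dioxo-1,4-dihydronaphthalen-7-yl]-4-methylpent-3-enyl 3-methylbut-2-enoate | COc1c([C@@H](CC=C(C)C)OC(=O)C=C(C)C)cc(OCOC)c2c1C(=O)C=CC2=O | intermediate
18 | (R)-1-(5-hydroxy-8-methoxy-1,4-dioxo-1,4-dihydronaphthalen-7-yl)-4-methylpent-3-enyl 3-methylbut-2-enoate | COc1c([C@@H](CC=C(C)C)OC(=O)C=C(C)C)cc(O)c2c1C(=O)C=CC2=O | target

**Step count**

Total steps: 10. Longest linear sequence: 10 steps (1 to 18).

**Steps most likely to fail**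

Step 6. The aryne may be captured by diisopropylamine or by aryllithium 9 before furan adds, or metalation may stall and return 7. The fallback sets out from 7 and comes back at 11. It separates metalation from aryne release and removes the amine from the trapping stage. Compound 7 is deprotonated with LiN(iPr)2 in THF at −78 °C without furan. Aryllithium 9, which should persist at that temperature, is quenched with 1,2-diiodoethane to give (R)-{1-[4-bromo-3-iodo-2-methoxy-5-(methoxymethoxy)phenyl]-4-methylpent-3-enyloxy}(tert-butyl)dimethylsilane F1. Treating the isolated F1 with n-BuLi in toluene and furan at −78 °C should effect iodine–lithium exchange and regenerate 9 in an amine-free medium. On warming, 9 loses LiBr to aryne 10, which furan traps to give 11.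

Step 7. The acid needed to open the oxygen bridge may also strip the acetal or the silyl ether, or start cationic reactions at the side-chain alkene, and the electron-rich naphthols may degrade before the oxygenation consumes them. The fallback sets out from 7 and comes back at 14. It replaces the diene, so that no acid isomerisation is needed. Aryne 10, generated from 7 as in step 6, is trapped with 2-methoxyfuran. This should give the C4-methoxy bridged ketal F2 and its orientation isomer, the C1-methoxy bridged ketal F4. Each opens spontaneously at the ketal carbon, F2 to 4,8-dimethoxy-5-(methoxymethoxy)-7-[(R)-1-(tert-butyldimethylsilyloxy)-4-methylpent-3-enyl]naphthalen-1-ol F3 and F4 to 4,5-dimethoxy-8-(methoxymethoxy)-6-[(R)-1-(tert-butyldimethylsilyloxy)-4-methylpent-3-enyl]naphthalen-1-ol F5. Oxidation of the mixture with PhI(OAc)2 in aqueous MeCN at 0 °C should turn both para-methoxy naphthols into quinone 14 with loss of methanol. The dialkoxy ring A, which has no free hydroxyl, should not react.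

Step 10. Acid may ionise the benzylic ester C–O bond, causing racemisation or elimination, or add across the side-chain alkene faster than it cleaves the acetal. The fallback sets out from 14 and comes back at 18. It removes the acetal before the ester exists and ends with a chemoselective acylation. Quinone 14 is treated with TFA in CH2Cl2 at 0 °C while the benzylic oxygen is still a robust silyl ether, to give 5-hydroxy-8-methoxy-7-[(R)-1-(tert-butyldimethylsilyloxy)-4-methylpent-3-enyl]naphthalene-1,4-dione F6. HF·pyridine then gives 5-hydroxy-7-[(R)-1-hydroxy-4-methylpent-3-enyl]-8-methoxynaphthalene-1,4-dione F7. Steglich coupling of F7 with one equivalent of 16 (DCC, catalytic DMAP) should acylate only the side-chain alcohol and give 18. The peri hydroxyl is hydrogen-bonded to the C4 carbonyl and is a poor nucleophile, as in the selective side-chain acylation of hydroxynaphthoquinones with chelated phenols.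

Further compounds
F1 | step 6 | (R)-{1-[4-bromo-3-iodo-2-methoxy-5-(methoxymethoxy)phenyl]-4-methylpent-3-enyloxy}(tert-butyl)dimethylsilane | COc1c(I)c(Br)c(OCOC)cc1[C@@H](CC=C(C)C)O[Si](C)(C)C(C)(C)C
F2 | step 7 | 4,8-dimethoxy-5-(methoxymethoxy)-7-[(R)-1-(tert-butyldimethylsilyloxy)-4-methylpent-3-enyl]-1,4-dihydro-1,4-epoxynaphthalene | COc1c([C@@H](CC=C(C)C)O[Si](C)(C)C(C)(C)C)cc(OCOC)c2c1C1C=CC2(OC)O1
F3 | step 7 | 4,8-dimethoxy-5-(methoxymethoxy)-7-[(R)-1-(tert-butyldimethylsilyloxy)-4-methylpent-3-enyl]naphthalen-1-ol | COc1c([C@@H](CC=C(C)C)O[Si](C)(C)C(C)(C)C)cc(OCOC)c2c(OC)ccc(O)c12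
F4 | step 7 | 1,8-dimethoxy-5-(methoxymethoxy)-7-[(R)-1-(tert-butyldimethylsilyloxy)-4-methylpent-3-enyl]-1,4-dihydro-1,4-epoxynaphthalene | COc1c([C@@H](CC=C(C)C)O[Si](C)(C)C(C)(C)C)cc(OCOC)c2c1C1(OC)C=CC2O1
F5 | step 7 | 4,5-dimethoxy-8-(methoxymethoxy)-6-[(R)-1-(tert-butyldimethylsilyloxy)-4-methylpent-3-enyl]naphthalen-1-ol | COc1c([C@@H](CC=C(C)C)O[Si](C)(C)C(C)(C)C)cc(OCOC)c2c(O)ccc(OC)c12
F6 | step 10 | 5-hydroxy-8-methoxy-7-[(R)-1-(tert-butyldimethylsilyloxy)-4-methylpent-3-enyl]naphthalene-1,4-dione | COc1c([C@@H](CC=C(C)C)O[Si](C)(C)C(C)(C)C)cc(O)c2c1C(=O)C=CC2=O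
F7 | step 10 | 5-hydroxy-7-[(R)-1-hydroxy-4-methylpent-3-enyl]-8-methoxynaphthalene-1,4-dione | COc1c([C@@H](CC=C(C)C)O)cc(O)c2c1C(=O)C=CC2=O
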